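## The problem

Compound 21 is a dearomatised, fully substituted phloroglucinol. A cyclohexadienone (ring A: C4a, C5, C6, C7, C8, C8a in chroman-4-one numbering) is fused through C4a–C8a to a 2,3-dimethyl-2,3-dihydropyran-4-one (ring B). It carries C3' of an octanoic acid at C6, and at the quaternary C8 a prenyl group and the methylene arm of a 2,2-dimethyl-3-isopropenylcyclobutane (ring C). The six stereocentres fall into four sets insulated from one another by the flat ring A: C2/C3 (R,R, trans), C8 (R), C3' (S) and the cis pair C1''/C3'' (R,S) of ring C. Control works only inside a set, since C3 is enolisable and settles trans to C2 and the cis relation in ring C is that of a pinane bicycle. Each set therefore needs its own catalyst or chiral-pool source, and any shortfall appears as a separable diastereomer. C8 is the hardest centre, because its two carbon arms differ only beyond the first methylene and it is created in the step that destroys aromaticity, where O-alkylation and attack at C6 compete. Once the isopropenyl and prenyl groups are present, strong Brønsted and Lewis acids are excluded (protonation next to ring C gives a cyclobutylcarbinyl cation that expands or opens), forcing base can expel O1 from C2 by a retro-oxa-Michael reaction, and a carbonyl group on ring C would make its α-carbon epimerisable. The decisive feature is that C6 bears CH(C5H11)CH2CO2H while its neighbour C5 bears an enol oxygen. Joining C1' to O5 gives the ring O5–C5–C6–C3'–C2'–C1', which after rearomatisation of ring A is a 4-pentyl-3,4-dihydrocoumarin of phloroglucinol, the formal [3+3] adduct of a C–C–O unit of the phenol with a chiral oct-2-enoyl azolium.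

## Retrosynthesis

**Disconnection 1, 21 to 20 (O5–C1' closed, no skeletal bond cut).** The carboxyl group is tied back to the enol oxygen on C5 as a six-membered enol lactone.
- An external ester would have to be put on and taken off, whereas this lactone exists from the first step.
- It keeps the acidic proton and the carboxylate away from the organozinc and palladium steps, and it blocks O5, so ring A of every earlier compound offers one free oxygen only.
- The gain is in handling, not in size.
- The forward reaction must open an activated enol ester without expelling O1 from C2 or epimerising C3. Cold dilute hydroxide should do so, because the leaving group is the anion of a β-tricarbonyl system and the resulting dianion resists further deprotonation.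

**Disconnection 2, 20 to 17 and 19 (C8–CH2 bond of the prenyl group).** Of the two exocyclic bonds at C8 this one should be formed last.
- Its electrophile is allylic and can be delivered as an η3-prenyl palladium cation inside a chiral ligand sphere. The other arm would demand substitution at a β-branched, sluggish primary carbon.
- The cut restores aromaticity, deletes the quaternary centre and leaves phenol 17 with the other five stereocentres in place.
- The forward reaction must choose carbon over oxygen, the carbon between two oxygens over the one bearing the lactone chain, the linear over the branched allyl terminus, and one face of a flat nucleophile.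
- Carbonate 19 (one step from prenol 18) releases only CO2 and tert-butanol, so no nucleophile appears that could open the lactone.

**Disconnection 3, 17 to 9 and 14 (bond from ring A to the methylene arm of ring C).** This is the most convergent cut, dividing C29 into a C19 aryl iodide and a C10 alkyl iodide.
- Forming the same bond by condensing the phenol with a formyl group on ring C and reducing would be one step shorter, but three things speak against it. The formyl-bearing carbon is the C1'' stereocentre and would be exposed to enol and enamine formation. The quinone methide on that path can erase the same centre by a 1,5-hydrogen shift. The usual amine or acid promoters attack the aryl lactone or the isopropenyl group.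
- A Negishi coupling of zinc reagent 16 (from 14) with 9, masked in the flask as silyl ether 15, is neutral and leaves every stereocentre untouched.
- It has to cope with a di-ortho-substituted, electron-rich iodide.

**Disconnection 4, 14 to 13, 12, 11 and 10 (functional-group changes, the C=CH2 bond, and the enone bond of a pinane).**
- Ring C with its gem-dimethyl group and cis-1,3 pattern is the cyclobutane of (1S,5S)-verbenone 10.
- Oxidative cleavage of the enone with loss of one carbon gives keto acid 11. Methylenation gives 12, reduction gives 13 and iodination gives 14.
- Building the ring de novo would have to create what the terpene supplies with both centres fixed by the bicycle.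
- The only demand is that the acetyl-bearing centre is not epimerised during methylenation.

**Disconnection 5, 9 to 8, 7 and 6 (C–I bond, H at C3, O1–C2 bond).**
- The iodine goes onto the only aromatic C–H of 8.
- Ring B is opened at O1–C2 to the tigloyl phenol 6. The alternative cut at C4–C4a would need a chiral acyl donor.
- Closure by a cinchona-catalysed oxa-Michael addition sets C2, gives mainly the cis isomer 7, and soft enolisation moves C3 to the trans isomer 8.
- The lactone serves a second purpose here. Of the two oxygens flanking the tigloyl group one is acylated, so only one ring can form.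
- The lactone cannot migrate to the other ortho oxygen by itself. The tetrahedral intermediate would be a bicyclo[2.2.2] system with an aromatic bridgehead, so nucleophile-free conditions preserve the regiochemistry.

**Disconnection 6, 6 to 4 and 5 (aryl–acyl bond).**
- Friedel–Crafts acylation with tigloyl chloride 5 brings in all five carbons of ring B at once.
- The reaction must select C8 of the chroman-2-one over C6.
- C6 lies between two aluminium-bound oxygens, one of them pushed towards it by the peri C4 substituent, whereas C8 has only one such neighbour.
- 5,7-Dihydroxy-4-alkylcoumarins show this preference.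

**Disconnection 7, 4 to 1 and 2 through 3 (aryl–C3' bond and O5–C1' bond).**
- Both bonds of the dihydropyranone ring that do not belong to the arene or the chain are cut together, which leads to phloroglucinol 1 and (E)-oct-2-enal 2, both commercial.
- Cutting only the ester bond would leave a chiral 3-aryloctanoic acid to be made separately. Cutting only the aryl bond would leave a conjugate addition lacking an obvious chiral controller.
- The oxidative carbene-catalysed annulation through acyl azolium 3 forms both bonds, the ring and C3' in one operation, and the threefold symmetry of 1 removes any regiochemical question.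

## Roads not taken

**Alternative 1:** The cut goes through ring C (bonds C1''–C4'' and C2''–C3'') and leads to prenyl pivalate A2 and a 3-methylbut-3-enamide of a C2-symmetric pyrrolidine, A3.
- *Forward step.* A3 is activated with triflic anhydride and a hindered base to the vinyl keteniminium salt A4, which adds stepwise across the double bond of A2. Hydrolysis gives cyclobutanone A1.
- *Merits.* Two ring bonds and both ring stereocentres form in one step. The regiochemistry is polarity-matched (central carbon to the methine, cation at the dimethyl carbon). Either enantiomer is available, and the result does not depend on the optical purity of a terpene. In these last two respects it is better than the chiral-pool route.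
- *Weak points.*
  - A4 has a diene-like π system that can react at its vinyl end or oligomerise.
  - A3 can slip into conjugation before activation.
  - A trisubstituted alkene with an allylic ester is a slow partner.
  - Both stereocentres of A1 are α to the ketone and one is also allylic, so the cis relation and the position of the double bond depend on avoiding enolisation.
  - The carbonyl group sits where 21 has a CH2 and must be removed without harming a 1,1-disubstituted alkene.
- *Comparison.* That amounts to about six operations for a fragment that 10 delivers in four, with the cis relation locked by the bicycle. This road covers ten of thirty-four carbons and two of six stereocentres and is silent on ring A, C3' and C8. It could replace steps 6 to 9 but cannot organise the synthesis.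

**Alternative 2:** Ring A is cut at C6–C7. This gives the dihydropyranone keto diester A6, in which C8 is already quaternary and bears a methyl ester, while C4a bears the ketone C5 with the chain from C6.
- *Forward step.* The enolate at C6 attacks the ester carbonyl (Dieckmann closure, 6-exo-trig) and gives A5, the 2-(trimethylsilyl)ethyl ester of 21, one fluoride step from the target.
- *Merits.* No dearomatisation takes place, so no carbon-versus-oxygen question arises. C8 is made as an α,α-dialkylated ester centre, a setting with mature auxiliary and catalytic methods. Here this road is better than the chosen plan, whose C8 step is its least precedented. The end game is also mild, and the β-tricarbonyl product is a thermodynamic sink.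
- *Weak points.*
  - A6 is hardly simpler than 21. It holds all six stereocentres, and its fully substituted 5-acyl-6-tert-alkyl dihydropyranone has no short construction, so the line becomes long and linear.
  - The closure must attack an ester next to a quaternary carbon.
  - A base strong enough for that finds other acidic sites (C3–H, C2'–H) and can expel O1 from C2.
- *Comparison.* The chosen plan buys ring A with its three oxygens, reaches the same oxidation pattern in eight linear steps, and has separable C8 epimers and a classical fallback to offset its weaker control of C8.

**Alternative 3:** Ring B is cut at O1–C2. The precursor is the tigloyl phenol that appears here as 6, and the product A7 is identical with 8.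
- *Forward step.* A bifunctional cinchona amine guides the phenolic oxygen to one face of the enone β-carbon, and C3 is fixed on protonation and equilibration.
- *Merits.* In precedent this is the stronger reaction, since 7-hydroxy-8-tigloyl benzopyranones are the very class on which it is known, whereas phloroglucinol is a new partner for an acyl azolium.
- *Weak points.* It forms a single C–O bond, kinetic protonation favours the cis isomer so a second operation is needed, and as a strategy it leaves open where 6, with C3' and the lactone, comes from.
- *Comparison.* The reaction is therefore adopted as steps 3 and 4 rather than rejected. The chosen key step adds a ring, two bonds and a stereocentre from two commercial compounds, and it provides the lactone that makes this oxa-Michael closure regiochemically unambiguous.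

Key step: step 1

Assumption: the antipode written for the bisphosphine ligand (step 12) is taken to be the one that gives the drawn configuration. Both antipodes are commercial, so a reversed sense of induction is met by exchanging the antipode without changing the route. Both antipodes of the triazolium salt (step 1) are also commercial, and the one that furnishes the drawn configuration of 4 is used.

Locants:
- Compounds 4 and 6 are numbered as chroman-2-ones.
- The tricycles 7 to 9, 15, 17 and 20 are numbered as pyrano[2,3-f]chromenes.
- Target atoms C8, C7, C6, C5, C4a, C8a correspond to tricycle atoms C6, C5, C4a, C10b, C10a, C6a.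
- Target C2, C3, C4 correspond to tricycle C8, C9, C10, and target C3' to tricycle C4.

## Steps

Step 1
Reactants: 1 phloroglucinol (anhydrous, 3 equiv); 2 (E)-oct-2-enal
Product: 4 (S)-5,7-dihydroxy-4-pentylchroman-2-one, via octenoyl azolium ion 3 (not isolated)
Conditions: cis-2-mesityl-5a,10b-dihydro-4H,6H-indeno[2,1-b][1,2,4]triazolo[4,3-d][1,4]oxazinium tetrafluoroborate (10 mol%, enantiomer chosen for the (S) product), 3,3',5,5'-tetra-tert-butyldiphenoquinone (1.1 equiv), iPr2NEt (0.5 equiv), 4 Å molecular sieves, THF, rt
Reagents that add atoms: none
Why: The free carbene adds to 2, and the resulting hydroxy-enamine (Breslow-type intermediate) is oxidised by the diphenoquinone to the unsaturated acyl azolium 3. A ring carbon of 1, activated as its phenoxide, bonds to C3 of 3, either directly (Michael addition) or after reversible addition of oxygen to the acyl carbon and a [3,3] shift of the Coates–Claisen type; this is the enantio-determining event. Tautomerisation restores the arene and leaves a saturated acyl azolium, which the ortho hydroxyl attacks in a 6-exo-trig lactonisation that closes the dihydropyranone ring and releases the carbene. The closest known reaction type is the oxidative carbene-catalysed [3+3] annulation of enals with 2-naphthols and with enols of 1,3-dicarbonyl compounds; 1 is at once a hydroxyarene and the tris-enol of a cyclic triketone. The single new stereocentre C4 (S) requires attack on the Si face of C3 of 3, the fused indane of the catalyst shielding the other face of the planar conjugated acyl azolium. No regiochemistry arises because the three ring carbons of 1 are equivalent. Mono-annulation is secured by the excess of cheap, water-extractable 1 and by the fact that in 4 one donor oxygen has become an ester oxygen, and simple O-acylation is no dead end because aryl enoates are re-activated by the carbene. The weak amine base limits γ-deprotonation of 3 and dry conditions prevent its hydrolysis.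

Step 2
Reactants: 4 (S)-5,7-dihydroxy-4-pentylchroman-2-one; 5 tigloyl chloride [(E)-2-methylbut-2-enoyl chloride]
Product: 6 (S)-5,7-dihydroxy-8-[(E)-2-methylbut-2-enoyl]-4-pentylchroman-2-one
Conditions: AlCl3 (4 equiv), CH2Cl2/PhNO2, 0 °C to rt; cold 1 M HCl
Reagents that add atoms: none
Why: Friedel–Crafts C-acylation of the aluminium phenoxide; C6 lies between two O–AlCl2 groups (one buttressed by the peri C4 substituent) while C8 has only one such neighbour, the preference known for 5,7-dihydroxy-4-alkylcoumarins. The low temperature should keep the enone from closing on O7 without stereocontrol and the lactone from a Fries-type shift.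

Step 3
Reactants: 6 (S)-5,7-dihydroxy-8-[(E)-2-methylbut-2-enoyl]-4-pentylchroman-2-one
Product: 7 (4S,8R,9S)-5-hydroxy-8,9-dimethyl-4-pentyl-3,4,8,9-tetrahydro-2H,10H-pyrano[2,3-f]chromene-2,10-dione (cis-dimethyl isomer, accompanied by some 8)
Conditions: (−)-quinine (20 mol%), PhCl, rt
Reagents that add atoms: none
Why: Cinchona-catalysed intramolecular oxa-Michael addition (6-endo-trig), known for 7-hydroxy-8-tigloyl benzopyranones: the quinuclidine nitrogen activates the 7-OH while the catalyst hydroxyl binds the enone, which should fix C8 as R, and kinetic protonation of the enol gives mainly the cis isomer. Only O7 can add because the other oxygen flanking the enone is held in the lactone, and the C4 centre is too remote to oppose the catalyst.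

Step 4
Reactants: 7 (4S,8R,9S)-cis-chromanone lactone
Product: 8 (4S,8R,9R)-5-hydroxy-8,9-dimethyl-4-pentyl-3,4,8,9-tetrahydro-2H,10H-pyrano[2,3-f]chromene-2,10-dione (trans-dimethyl isomer)
Conditions: MgI2 (1 equiv), Et3N (2 equiv), CH2Cl2/Et2O, rt
Reagents that add atoms: none
Why: Soft enolisation (Mg2+ on the ketone, tertiary amine as base) reversibly removes H9, and reprotonation settles on the more stable diequatorial trans isomer, so C9 becomes R under thermodynamic control. The conditions are too mild for expulsion of the phenoxide, so C8 is kept; remaining cis isomer and any diastereomer from leakage in steps 1 or 3 are removed here by chromatography or crystallisation.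

Step 5
Reactants: 8 (4S,8R,9R)-trans-chromanone lactone
Product: 9 (4S,8R,9R)-5-hydroxy-6-iodo-8,9-dimethyl-4-pentyl-3,4,8,9-tetrahydro-2H,10H-pyrano[2,3-f]chromene-2,10-dione
Conditions: NIS (1.05 equiv), MeCN, 0 °C, dark
Reagents that add atoms: N-iodosuccinimide, O=C1CCC(=O)N1I
Why: Electrophilic aromatic iodination; C6 is the only ring C–H and lies ortho to the free hydroxyl and to the ether oxygen, so no regiochemical question arises.

Step 6
Reactants: 10 (1S,5S)-(−)-verbenone
Product: 11 (1S,3R)-3-acetyl-2,2-dimethylcyclobutane-1-carboxylic acid (cis-pinononic acid)
Conditions: RuCl3·xH2O (2 mol%), NaIO4 (4.2 equiv), EtOAc/MeCN/H2O, rt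
Reagents that add atoms: sodium periodate, [Na+].[O-]I(=O)(=O)=O; water, O
Why: RuO4-catalysed oxidative cleavage of the enone double bond; the α-keto acid first formed loses CO2 oxidatively. The two bridgehead centres are not touched and become the cis-1,3 pair of ring C; recrystallisation of the acid should make up for imperfect optical purity of the terpene.

Step 7
Reactants: 11 cis-pinononic acid
Product: 12 (1S,3S)-2,2-dimethyl-3-(prop-1-en-2-yl)cyclobutane-1-carboxylic acid
Conditions: Ph3PCH3Br (2.5 equiv), KOtBu (2.5 equiv), THF, 0 °C to rt; then dilute HCl
Reagents that add atoms: methyltriphenylphosphonium bromide, C[P+](c1ccccc1)(c1ccccc1)c1ccccc1.[Br-]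
Why: Wittig methylenation of the carboxylate salt, the first equivalent of ylide serving as base. Enolisation towards the ring carbon would place an exocyclic double bond on the four-membered ring and is disfavoured against deprotonation of the methyl group, so the cis relation should be retained.

Step 8
Reactants: 12 isopropenyl acid
Product: 13 [(1S,3S)-2,2-dimethyl-3-(prop-1-en-2-yl)cyclobutyl]methanol
Conditions: LiAlH4, Et2O, 0 °C to rt
Reagents that add atoms: none
Why: Hydride reduction of a carboxylic acid to the primary alcohol; the isolated alkene and both stereocentres are inert.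

Step 9
Reactants: 13 cyclobutylmethanol
Product: 14 (1S,3S)-1-(iodomethyl)-2,2-dimethyl-3-(prop-1-en-2-yl)cyclobutane
Conditions: I2, PPh3, imidazole, CH2Cl2, 0 °C
Reagents that add atoms: iodine, II
Why: Appel iodination by SN2 displacement at the primary carbon under neutral conditions, so no cyclobutylcarbinyl cation and no rearrangement are involved.

Step 10
Reactants: 9 aryl iodide; 14 alkyl iodide
Product: 17 (4S,8R,9R)-6-{[(1R,3S)-2,2-dimethyl-3-(prop-1-en-2-yl)cyclobutyl]methyl}-5-hydroxy-8,9-dimethyl-4-pentyl-3,4,8,9-tetrahydro-2H,10H-pyrano[2,3-f]chromene-2,10-dione, via trimethylsilyl ether 15 (not isolated), via alkylzinc iodide 16 (not isolated)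
Conditions: 14, Zn, LiCl, THF, 40 °C; separately 9, N,O-bis(trimethylsilyl)acetamide (1.1 equiv), THF, rt; combine, Pd(OAc)2 (3 mol%), SPhos (6 mol%), rt to 45 °C; aq. citric acid
Reagents that add atoms: none
Why: Negishi sp2–sp3 coupling; LiCl-assisted insertion of Zn into the primary C–I bond gives 16, and transient O-silylation of the acidic phenol prevents its protonolysis. The dialkylbiaryl phosphine should speed oxidative addition to the di-ortho-substituted iodide and let reductive elimination outrun β-hydride elimination. Ketone and lactone are inert to alkylzinc halides, no stereocentre is involved, and the silyl ether falls off on mildly acidic work-up.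

Step 11
Reactants: 18 3-methylbut-2-en-1-ol (prenol)
Product: 19 tert-butyl 3-methylbut-2-en-1-yl carbonate
Conditions: n-BuLi, THF, −78 to 0 °C; Boc2O
Reagents that add atoms: di-tert-butyl dicarbonate, CC(C)(C)OC(=O)OC(=O)OC(C)(C)C
Why: O-acylation of the lithium alkoxide with the dicarbonate, the standard entry to allylic tert-butyl carbonates.

Step 12
Reactants: 17 phenol; 19 tert-butyl prenyl carbonate
Product: 20 (4S,6R,8R,9R)-6-{[(1R,3S)-2,2-dimethyl-3-(prop-1-en-2-yl)cyclobutyl]methyl}-8,9-dimethyl-6-(3-methylbut-2-en-1-yl)-4-pentyl-3,4,8,9-tetrahydro-2H-pyrano[2,3-f]chromene-2,5,10(6H)-trione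
Conditions: Pd2(dba)3·CHCl3 (2.5 mol%), (R,R)-DACH-phenyl bisphosphine ligand [N,N'-((1R,2R)-cyclohexane-1,2-diyl)bis(2-(diphenylphosphino)benzamide)] (6 mol%), toluene, 0 °C to rt
Reagents that add atoms: none
Why: Proposed new method: zerovalent palladium ionises 19 to a cationic η3-prenyl complex, CO2 and tert-butoxide, which deprotonates the acidic phenol of 17; the delocalised phenoxide (a vinylogous carboxylate, para to the chromanone carbonyl) attacks the unsubstituted allyl terminus through C6, the ring carbon flanked by two oxygens, while any aryl prenyl ether formed at oxygen is re-ionised and funnelled to the C-alkylated dienone, attack at the substituted terminus would join two quaternary carbons and is excluded, and the chiral pocket of the ligand selects the face of the flat nucleophile and thereby sets C6 as R; the closest known reaction types are the palladium-catalysed dearomative allylation of phloroglucinol ethers with allyl carbonates (racemic), the asymmetric allylic dearomatisation of 1,3-disubstituted 2-naphthols and the asymmetric linear prenylation of 3-substituted oxindoles with the same ligand family (Tsuji–Trost manifold), and new is the union of prenyl donor, phloroglucinol-type phenol and catalyst-controlled face selection.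

Step 13
Reactants: 20 dearomatised enol lactone
Product: 21 (3S)-3-[(2R,3R,8R)-8-{[(1R,3S)-2,2-dimethyl-3-(prop-1-en-2-yl)cyclobutyl]methyl}-5-hydroxy-2,3-dimethyl-8-(3-methylbut-2-en-1-yl)-4,7-dioxo-3,4,7,8-tetrahydro-2H-chromen-6-yl]octanoic acid (CNP0208815.1)
Conditions: LiOH (2.5 equiv), THF/H2O, 0 °C; then 1 M HCl to pH 3 to 4, 0 °C
Reagents that add atoms: lithium hydroxide, [Li+].[OH-]; water, O
Why: Saponification of an activated enol ester whose leaving group is the anion of a β-tricarbonyl system, so it should be fast at 0 °C. The carboxylate–enolate dianion resists deprotonation at C3 and expulsion of O1, which protects C2 and C3. Brief mild acidification gives the free acid with the C5 enol hydrogen-bonded to the C4 carbonyl and does not touch the two alkenes.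

## Compound list

1 | phloroglucinol (benzene-1,3,5-triol) | Oc1cc(O)cc(O)c1 | starting material
2 | (E)-oct-2-enal | CCCCC/C=C/C=O | starting material
3 | (E)-oct-2-enoyl azolium ion (acyl group on the carbene carbon of the cis-fused 2-mesityl indeno-oxazino-triazolium catalyst, whose stereochemistry is not shown) | CCCCC/C=C/C(=O)c1n2c(n[n+]1-c1c(C)cc(C)cc1C)COC1Cc3ccccc3C21 | intermediate
4 | (S)-5,7-dihydroxy-4-pentylchroman-2-one | O=C1C[C@H](CCCCC)c2c(O)cc(O)cc2O1 | intermediate
5 | tigloyl chloride | C/C=C(\C)C(=O)Cl | starting material
6 | (S)-5,7-dihydroxy-8-[(E)-2-methylbut-2-enoyl]-4-pentylchroman-2-one | O=C1C[C@H](CCCCC)c2c(O)cc(O)c(C(=O)/C(C)=C/C)c2O1 | intermediate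
7 | (4S,8R,9S)-5-hydroxy-8,9-dimethyl-4-pentyl-3,4,8,9-tetrahydro-2H,10H-pyrano[2,3-f]chromene-2,10-dione | O=C1C[C@H](CCCCC)c2c(O)cc3O[C@H](C)[C@H](C)C(=O)c3c2O1 | intermediate
8 | (4S,8R,9R)-5-hydroxy-8,9-dimethyl-4-pentyl-3,4,8,9-tetrahydro-2H,10H-pyrano[2,3-f]chromene-2,10-dione | O=C1C[C@H](CCCCC)c2c(O)cc3O[C@H](C)[C@@H](C)C(=O)c3c2O1 | intermediate
9 | (4S,8R,9R)-5-hydroxy-6-iodo-8,9-dimethyl-4-pentyl-3,4,8,9-tetrahydro-2H,10H-pyrano[2,3-f]chromene-2,10-dione | O=C1C[C@H](CCCCC)c2c(O)c(I)c3O[C@H](C)[C@@H](C)C(=O)c3c2O1 | intermediate
10 | (1S,5S)-(−)-verbenone | CC1=CC(=O)[C@H]2C[C@@H]1C2(C)C | starting material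
11 | (1S,3R)-3-acetyl-2,2-dimethylcyclobutane-1-carboxylic acid | CC(=O)[C@@H]1C[C@H](C(=O)O)C1(C)C | intermediate
12 | (1S,3S)-2,2-dimethyl-3-(prop-1-en-2-yl)cyclobutane-1-carboxylic acid | C=C(C)[C@@H]1C[C@H](C(=O)O)C1(C)C | intermediate
13 | [(1S,3S)-2,2-dimethyl-3-(prop-1-en-2-yl)cyclobutyl]methanol | C=C(C)[C@@H]1C[C@H](CO)C1(C)C | intermediate
14 | (1S,3S)-1-(iodomethyl)-2,2-dimethyl-3-(prop-1-en-2-yl)cyclobutane | C=C(C)[C@@H]1C[C@H](CI)C1(C)C | intermediate
15 | 5-O-trimethylsilyl ether of 9 | O=C1C[C@H](CCCCC)c2c(O[Si](C)(C)C)c(I)c3O[C@H](C)[C@@H](C)C(=O)c3c2O1 | intermediate
16 | {[(1S,3S)-2,2-dimethyl-3-(prop-1-en-2-yl)cyclobutyl]methyl}zinc iodide | C=C(C)[C@@H]1C[C@H](C[Zn]I)C1(C)C | intermediate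
17 | (4S,8R,9R)-6-{[(1R,3S)-2,2-dimethyl-3-(prop-1-en-2-yl)cyclobutyl]methyl}-5-hydroxy-8,9-dimethyl-4-pentyl-3,4,8,9-tetrahydro-2H,10H-pyrano[2,3-f]chromene-2,10-dione | C=C(C)[C@@H]1C[C@H](Cc2c(O)c3c(OC(=O)C[C@@H]3CCCCC)c3c2O[C@H](C)[C@@H](C)C3=O)C1(C)C | intermediate
18 | 3-methylbut-2-en-1-ol | CC(C)=CCO | starting material
19 | tert-butyl 3-methylbut-2-en-1-yl carbonate | CC(C)=CCOC(=O)OC(C)(C)C | intermediate
20 | (4S,6R,8R,9R)-6-{[(1R,3S)-2,2-dimethyl-3-(prop-1-en-2-yl)cyclobutyl]methyl}-8,9-dimethyl-6-(3-methylbut-2-en-1-yl)-4-pentyl-3,4,8,9-tetrahydro-2H-pyrano[2,3-f]chromene-2,5,10(6H)-trione | C=C(C)[C@@H]1C[C@H](C[C@@]2(CC=C(C)C)C(=O)C4=C(OC(=O)C[C@@H]4CCCCC)C3=C2O[C@H](C)[C@@H](C)C3=O)C1(C)C | intermediate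
21 | (3S)-3-[(2R,3R,8R)-8-{[(1R,3S)-2,2-dimethyl-3-(prop-1-en-2-yl)cyclobutyl]methyl}-5-hydroxy-2,3-dimethyl-8-(3-methylbut-2-en-1-yl)-4,7-dioxo-3,4,7,8-tetrahydro-2H-chromen-6-yl]octanoic acid | C=C(C)[C@@H]1C[C@H](C[C@@]2(CC=C(C)C)C(=O)C([C@@H](CCCCC)CC(=O)O)=C(O)C3=C2O[C@H](C)[C@@H](C)C3=O)C1(C)C | target

## Step count and least certain steps

Total: 13 steps. Longest linear sequence: 8 steps (1, 2, 3, 4, 5, 10, 12, 13). The ring C branch (steps 6 to 9) joins at step 10 and the carbonate (step 11) at step 12.

**Step 12 (labelled step).**
- *What may go wrong.* Persistent O-prenylation if re-ionisation of the aryl ether is slow, alkylation at the other ortho carbon (C4a), and weak or mismatched facial selection, because the ligand must distinguish two faces of a large flat nucleophile whose own stereocentres are remote.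
- *Fallback (known chemistry), from 17 back to 20.* The lithium phenoxide (LiHMDS, toluene, −78 to 0 °C) is alkylated with prenyl bromide. This is the classical alkylative dearomatisation of phloroglucinol-type phenols, in which a non-polar medium and a tightly bound counter-ion favour carbon. No face control is expected, so 20 is separated by chromatography from its C6 epimer, (4S,6S,8R,9R)-trione F1.

**Step 1 (key step).**
- *What may go wrong.* Sluggish C-attack of a monocyclic phenol relative to O-acylation, a second annulation of the product, γ-deprotonation of the β-alkyl acyl azolium, and lower enantioselectivity than with β-aryl enals.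
- *Fallback, from 1 back to 4.* Pechmann condensation of 1 with ethyl 3-oxooctanoate (MeSO3H, rt) gives 5,7-dihydroxy-4-pentylcoumarin F2. Asymmetric conjugate reduction of F2 with CuH (Cu(OAc)2·H2O, the appropriate antipode of DTBM-SEGPHOS, diethoxymethylsilane, t-BuOH, toluene), followed by acidic work-up to cleave silyl ethers and re-close the lactone, returns to 4.

**Step 2.**
- *What may go wrong.* Acylation at C6 or at both free carbons, premature unselective closure of the enone on O7 under the Lewis acid, and addition of HCl to the enone.
- *Fallback, from 4 back to 17.* The order of the two electrophilic substitutions is inverted, so that the intrinsically more reactive C6 takes the halogen first.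
  - NBS (MeCN, −20 °C) gives (S)-6-bromo-5,7-dihydroxy-4-pentylchroman-2-one F3.
  - Acylation with 5 can then go only to C8 and gives the 6-bromo-8-tigloyl compound F4.
  - The conditions of steps 3 and 4 give the bromo analogue of 9, F5.
  - F5 enters the coupling of step 10 in place of 9 and returns to 17.

**Step 3.**
- *What may go wrong.* Erosion of facial selectivity by uncatalysed background closure or by a poorer fit of the saturated lactone in the catalyst pocket, and slow transacylation of the lactone by the catalyst hydroxyl.
- *Fallback, from 6 back to 8.* Closure under plain base (K2CO3, 2-butanone, reflux) gives the thermodynamic trans isomers without control at C8 of the tricycle. Because of the fixed C4 centre these are diastereomers, so 8 is separated from the (4S,8S,9S) isomer F6. F6 is re-exposed to the base, where retro-oxa-Michael opening and re-closure regenerate the mixture for recycling.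

**Step 10.**
- *What may go wrong.* Slow oxidative addition at the hindered, electron-rich iodide leading to protodeiodination, ring opening through radical intermediates during zinc insertion, and β-hydride elimination.
- *Fallback, from 13 and 8 back to 17 (steps 5 and 9 are omitted).*
  - Dess–Martin oxidation of 13 gives (1S,3S)-2,2-dimethyl-3-(prop-1-en-2-yl)cyclobutane-1-carbaldehyde F7.
  - F7 is condensed with 8 under a mild diphenyl phosphate catalyst in the presence of Hantzsch ester.
  - The ortho-quinone methide F8 formed in the flask is reduced at once to 17.
  - The hydride donor must be present from the start, to outrun epimerisation of F7 and hydrogen shift in F8.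

## Further compounds

F1 | step 12 | (4S,6S,8R,9R)-C6 epimer of 20 | C=C(C)[C@@H]1C[C@H](C[C@]2(CC=C(C)C)C(=O)C4=C(OC(=O)C[C@@H]4CCCCC)C3=C2O[C@H](C)[C@@H](C)C3=O)C1(C)C
F2 | step 1 | 5,7-dihydroxy-4-pentyl-2H-chromen-2-one | CCCCCc1cc(=O)oc2cc(O)cc(O)c12
F3 | step 2 | (S)-6-bromo-5,7-dihydroxy-4-pentylchroman-2-one | O=C1C[C@H](CCCCC)c2c(O)c(Br)c(O)cc2O1
F4 | step 2 | (S)-6-bromo-5,7-dihydroxy-8-[(E)-2-methylbut-2-enoyl]-4-pentylchroman-2-one | O=C1C[C@H](CCCCC)c2c(O)c(Br)c(O)c(C(=O)/C(C)=C/C)c2O1
F5 | step 2 | (4S,8R,9R)-6-bromo-5-hydroxy-8,9-dimethyl-4-pentyl-3,4,8,9-tetrahydro-2H,10H-pyrano[2,3-f]chromene-2,10-dione | O=C1C[C@H](CCCCC)c2c(O)c(Br)c3O[C@H](C)[C@@H](C)C(=O)c3c2O1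
F6 | step 3 | (4S,8S,9S)-5-hydroxy-8,9-dimethyl-4-pentyl-3,4,8,9-tetrahydro-2H,10H-pyrano[2,3-f]chromene-2,10-dione | O=C1C[C@H](CCCCC)c2c(O)cc3O[C@@H](C)[C@H](C)C(=O)c3c2O1
F7 | step 10 | (1S,3S)-2,2-dimethyl-3-(prop-1-en-2-yl)cyclobutane-1-carbaldehyde | C=C(C)[C@@H]1C[C@H](C=O)C1(C)C
F8 | step 10 | ortho-quinone methide from 8 and F7 (6-cyclobutylmethylidene-2,5,10-trione, double-bond geometry open) | C=C(C)[C@@H]1C[C@H](C=C2C(=O)C4=C(OC(=O)C[C@@H]4CCCCC)C3=C2O[C@H](C)[C@@H](C)C3=O)C1(C)C
A1 | alternative 1 | cis-2-isopropenyl-3,3-dimethyl-4-(pivaloyloxymethyl)cyclobutanone (configuration as in ring C of 21) | C=C(C)[C@@H]1C(=O)[C@H](COC(=O)C(C)(C)C)C1(C)C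
A2 | alternative 1 | prenyl pivalate | CC(C)=CCOC(=O)C(C)(C)C
A3 | alternative 1 | 1-[(2S,5S)-2,5-dimethylpyrrolidin-1-yl]-3-methylbut-3-en-1-one | C=C(C)CC(=O)N1[C@@H](C)CC[C@@H]1C
A4 | alternative 1 | vinyl keteniminium triflate from A3 | C=C(C)C=C=[N+]1[C@@H](C)CC[C@@H]1C.[O-]S(=O)(=O)C(F)(F)F
A5 | alternative 2 | 2-(trimethylsilyl)ethyl ester of 21 | C=C(C)[C@@H]1C[C@H](C[C@@]2(CC=C(C)C)C(=O)C([C@@H](CCCCC)CC(=O)OCC[Si](C)(C)C)=C(O)C3=C2O[C@H](C)[C@@H](C)C3=O)C1(C)C
A6 | alternative 2 | dihydropyranone keto diester (methyl ester on the quaternary carbon, side-chain ketone on the ring) | C=C(C)[C@@H]1C[C@H](C[C@@](CC=C(C)C)(C(=O)OC)C2=C(C(=O)C[C@@H](CCCCC)CC(=O)OCC[Si](C)(C)C)C(=O)[C@H](C)[C@@H](C)O2)C1(C)C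
A7 | alternative 3 | (4S,8R,9R)-5-hydroxy-8,9-dimethyl-4-pentyl-3,4,8,9-tetrahydro-2H,10H-pyrano[2,3-f]chromene-2,10-dione (identical with 8) | O=C1C[C@H](CCCCC)c2c(O)cc3O[C@H](C)[C@@H](C)C(=O)c3c2O1
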